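It is impossible to read this row as a yield that climbs with reagent: the blue run, at 4.4 equiv, holds 15% of single product at 0.667 min but 4% at 2.00 min.

in all of them: substrate 0.052 M
- teal: reagent 0.36 equiv; run made earlier
- blue: reagent 4.4 equiv; run made earlier
- cedar: reagent 0.250 equiv; time 15 min
- maple: reagent 0.500 equiv; time 15 min
- oak: reagent 1.00 equiv; time 15 min
- larch: reagent 2.00 equiv; time 15 min
- alder: reagent 4.00 equiv; time 15 min

| run | time / min | single product / % | substrate / % |
|---|---|---|---|
| teal | 0.667 | 5 | 92 |
| teal | 1.00 | 11 | 88 |
| teal | 2.00 | 15 | 81 |
| teal | 4.00 | 18 | 74 |
| teal | 8.00 | 17 | 76 |
| blue | 0.667 | 15 | 31 |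
| blue | 2.00 | 4 | 5 |
| blue | 4.00 | 1 | 3 |
| blue | 5.00 | 4 | 0 |
| blue | 8.00 | 4 | 0 |

(standard deviation of a reading: 1.5 percentage points)

- "hardly changes" means that all values lie within two and a half points (for a concentration: within two and a half percent of the largest)

* amount of single product at the end, in percent of the substrate charged for cedar, maple, oak, larch, alder, in this order
* how the row runs (rises, then falls / rises all the way / hardly changes / falls, then rises / falls all the way)

We follow one reagent molecule and take the events in order of speed.

1. Substrate in the blue run falls to 31% by 0.667 min, so a substrate molecule there lasts about 0.570 min, as a reading.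

2. The reagent molecule reaches a fork: substrate or single product. While little substrate is lost, twice the lost substrate not found as single product, divided by the square of the loss, measures that fork. Teal at 4.00 min gives, as a reading, 2.37, our fork ratio: how many times more readily one single product takes reagent than one substrate does, the usual selectivity factor.

3. Single product in the blue run therefore lasts about 0.241 min, a shorter time than substrate.

4. Teal stalls: substrate reads 74% at 4.00 min and 76% at 8.00 min. The asked 15 min is longer than that stall time, so we expect the low-reagent flasks to be read after they have stopped.

5. The rule, while reagent is present: single product gains as long as substrate exceeds the fork ratio times single product, and loses once substrate falls below that. Assuming both steps are first order in reagent, the balance comes at 53.2% substrate and 22.5% single product. So we expect a rise, then a fall.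

The forecast gives 15%, 20%, 19%, 5%, 3%: rises, then falls. Its ground: “That fits the reagent running out, with the product also consuming reagent”. Its fork ratio is 2.7, and our high point stands above its 20%.

The flasks give 14.9%, 20.0%, 19.8%, 8.12%, 0.0108%: rises, then falls.

    substrate + reagent → single product (k = 9.90 L mol⁻¹ min⁻¹)
    reagent + single product → bis adduct (k = 26.0 L mol⁻¹ min⁻¹)
    reagent + bis adduct → tris adduct (k = 5.90 L mol⁻¹ min⁻¹)
    reagent + tris adduct ⇌ tetra adduct (K = 8.50 L mol⁻¹, k = 35.0 L mol⁻¹ min⁻¹)
    substrate → decomposition product (k = 2.50 × 10⁻⁵ min⁻¹)

Cedar ends on the gaining side of the rule, with substrate 80.1% against 35.3% and reagent down to 0.0093% of its charge. The shrinking supply of reagent shows in cedar: with reagent held at its charge, cedar ends at 8.53% instead of 14.9%. Maple also ends on the gaining side, with substrate 66% against 47.3%, while oak ends on the losing side, with substrate 43.4% against 46.9%, and the row turns at 0.72 equiv.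

All runs stem from a simulated flask on assumed constants, noise included.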